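## Retrosynthetic overview
1. Glabrol comes from its 7,4′-bis-TBS ether by mildly acidic fluoride, so nothing basic touches C2 once it is set.
2. Ring C is made last. One new step forms the C2–C3 bond, the pyranone ring and the (2S) centre: a catalytic enantioconvergent Petasis–Ferrier-type [1,3] O→C rearrangement of a racemic 2-aryl-4-methylene-4H-1,3-benzodioxine.
3. That enol acetal comes from Petasis methylenation of a 2-aryl-4H-1,3-benzodioxin-4-one. The dioxinone comes from acetal union (O1–C2 bond) of a ring-A salicylic acid with a ring-B benzaldehyde.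
4. The ring-A acid comes from methyl 2,4-dihydroxybenzoate (1,1-dimethylallyl ether, then aromatic Claisen, prenyl at future C8). The ring-B aldehyde comes from 4-hydroxy-3-iodobenzaldehyde (Stille prenylation, future C3′).
5. Ring order: benzene rings A and B are bought, then the temporary dioxinone ring is formed, then ring C.

Assumption: only skeleton-building compounds are numbered. Catalysts, bases, silylating and methylenating reagents are given by name, with SMILES where they add atoms.

## Route

**Step 1**
Reactants: 1 methyl 2,4-dihydroxybenzoate; 2 3-chloro-3-methylbut-1-yne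
Product: 3 methyl 2-hydroxy-4-[(2-methylbut-3-yn-2-yl)oxy]benzoate
Conditions: 2 (1.5 equiv), K2CO3, KI, CuI (10 mol %), acetone, reflux
Reagents that add atoms: 3-chloro-3-methylbut-1-yne (2), C#CC(C)(C)Cl
Why: Cu-assisted propargylic O-alkylation (Williamson type); the 2-OH is hydrogen-bonded to the ester and stays inert, so only the 4-OH is etherified.

**Step 2**
Reactants: 3
Product: 4 methyl 2-hydroxy-4-[(2-methylbut-3-en-2-yl)oxy]benzoate
Conditions: H2 (1 atm), Lindlar catalyst, quinoline, EtOAc, rt
Reagents that add atoms: none (H2 only)
Why: Lindlar semihydrogenation stops at the terminal alkene and leaves the ester, phenol and arene untouched.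

**Step 3**
Reactants: 4
Product: 5 methyl 2,4-dihydroxy-3-(3-methylbut-2-en-1-yl)benzoate
Conditions: PhNEt2, 140 °C, 3 h, Ar
Reagents that add atoms: none
Why: Aromatic Claisen [3,3] rearrangement and rearomatisation turn the 1,1-dimethylallyl ether into a linear prenyl group; chelation of the 2-OH to the ester fixes C3=C4 double-bond character, so migration goes to C3, and any minor C5 isomer is removed by chromatography.

**Step 4**
Reactants: 5
Product: 6 2,4-dihydroxy-3-(3-methylbut-2-en-1-yl)benzoic acid
Conditions: KOH (4 M aq), MeOH, 65 °C; then cold 1 M citric acid to pH 3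
Reagents that add atoms: potassium hydroxide, [K+].[OH-] (its O ends up in the CO2H)
Why: BAc2 saponification; the prenyl group is base-stable, and cold mild acidification avoids both decarboxylation and chroman formation.

**Step 5**
Reactants: 6
Product: 7 4-[(tert-butyldimethylsilyl)oxy]-2-hydroxy-3-(3-methylbut-2-en-1-yl)benzoic acid
Conditions: TBSCl (2.3 equiv), imidazole, DMF, rt; then AcOH/THF/H2O, rt
Reagents that add atoms: TBSCl, CC(C)(C)[Si](C)(C)Cl
Why: Silyl ether formation at the free 4-OH (the chelated, doubly flanked 2-OH does not react); the TBS ester that forms alongside is hydrolysed selectively by aqueous AcOH, which aryl TBS ethers tolerate.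

**Step 6**
Reactants: 8 4-hydroxy-3-iodobenzaldehyde
Product: 9 4-[(tert-butyldimethylsilyl)oxy]-3-iodobenzaldehyde
Conditions: TBSCl, imidazole, CH2Cl2, rt
Reagents that add atoms: TBSCl, CC(C)(C)[Si](C)(C)Cl
Why: Standard phenol silylation; the aldehyde and the C–I bond are inert.

**Step 7**
Reactants: 9; 10 tributyl(3-methylbut-2-en-1-yl)stannane
Product: 11 4-[(tert-butyldimethylsilyl)oxy]-3-(3-methylbut-2-en-1-yl)benzaldehyde
Conditions: 10 (1.2 equiv), Pd(PPh3)4 (5 mol %), DMF, 90 °C; K2CO3/silica chromatography
Reagents that add atoms: tributyl(prenyl)stannane (10), CCCC[Sn](CCCC)(CCCC)CC=C(C)C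
Why: Stille cross-coupling at the C–I bond with C–C formation at the unsubstituted allyl terminus gives the linear prenyl arene; the neutral conditions spare the aldehyde and the aryl TBS ether.

**Step 8**
Reactants: 7; 11
Product: 12 rac-7-(TBSO)-2-[4-(TBSO)-3-prenylphenyl]-8-prenyl-4H-1,3-benzodioxin-4-one (racemic at the acetal carbon C2)
Conditions: (i) HMDS, CH2Cl2, rt, concentrate; (ii) 11, TMSOTf (10 mol %), 2,6-di-tert-butyl-4-methylpyridine (15 mol %), CH2Cl2, −78 °C; pyridine quench
Reagents that add atoms: none retained (TMS groups from HMDS, C[Si](C)(C)N[Si](C)(C)C, leave as (TMS)2O)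
Why: Noyori-type silyl acetalisation (the "union" of the Petasis–Ferrier tactic); TMSOTf activates the aldehyde toward the bis-TMS salicylate and loss of (TMS)2O drives closure of the six-membered O-aryl/O-acyl acetal, whose racemic centre is irrelevant because step 10 erases it; buffered −78 °C conditions spare the prenyl and OTBS groups.

**Step 9**
Reactants: 12
Product: 13 rac-7-(TBSO)-2-[4-(TBSO)-3-prenylphenyl]-4-methylidene-8-prenyl-4H-1,3-benzodioxine
Conditions: Cp2TiMe2 (2.5 equiv), PhMe, 70 °C, dark; hexane, then filtration through Et3N-washed basic alumina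
Reagents that add atoms: dimethyltitanocene, [CH3-].[CH3-].[Ti+4].c1cc[cH-]c1.c1cc[cH-]c1 (delivers CH2 in place of the carbonyl O)
Why: Petasis methylenation (Cp2Ti=CH2 [2+2]/retro-[2+2]) on the only carbonyl present; the reagent is neutral and not Lewis acidic, so the acetal, silyl ethers and trisubstituted alkenes survive.

**Step 10 (key step)**
Reactants: 13
Product: 14 (2S)-7-(TBSO)-2-[4-(TBSO)-3-prenylphenyl]-8-prenyl-2,3-dihydro-4H-chromen-4-one
Conditions: chiral IDPi acid (5 mol %; BINOL-derived imidodiphosphorimidate, 3,3′ = 9-phenanthryl, N-Tf core) + methallyl-TMS (8 mol %), PhMe, rt, 15 min (gives TMS–IDPi); then 13 (0.03 M), PhMe/CH2Cl2 4:1, 4 Å MS, −78 °C, 24 h; Et3N quench at −78 °C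
Reagents that add atoms: none (isomerisation)
Why: Proposed new method: TMS–IDPi silylates the enol-ether oxygen O3 and the C2–O3 bond ionises (the cation is stabilised by the aryloxy O1 and the p-silyloxyaryl ring), which erases the racemic acetal centre and gives an achiral aryl-oxocarbenium tethered to a TMS enol ether in contact with the confined chiral anion; after rotation about C4–C4a the enol-silane carbon closes irreversibly on one face of C2 (six-membered Mukaiyama-aldol-type closure), forming C2–C3, ring C and the stereocentre, and TMS+ passes from the product ketone to the next substrate; the only counter-anion present is chiral and the slight excess of methallyl-TMS scavenges stray protons, so no achiral background catalyst is available, and the enol silane is >10^4 times more nucleophilic than the prenyl alkenes, so Prins cyclisation should not compete; the closest known reactions are the Petasis–Ferrier rearrangement of aliphatic 4-methylene-1,3-dioxanes with stoichiometric Me2AlCl (substrate control only), the chiral-phosphoric-acid aza-Petasis–Ferrier rearrangement, and silylium/IDPi Mukaiyama additions to oxocarbenium ions; there is no reliable model for the sense of induction, so the catalyst antipode that gives 2S is identified in the first run by CD/rotation (both are made from (R)- or (S)-BINOL) and ee is upgraded by recrystallising 14 if needed.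

**Step 11**
Reactants: 14
Product: 15 (2S)-glabrol
Conditions: KHF2 (5 equiv), MeOH/THF, 0 °C to rt
Reagents that add atoms: none
Why: Fluoride cleavage of the phenolic TBS ethers in a weakly acidic medium; with no base there is no retro-oxa-Michael racemisation at C2, and the medium is too mild to cyclise the o-prenylphenols to chromans.

## Compound list
1 | methyl 2,4-dihydroxybenzoate | COC(=O)c1ccc(O)cc1O | starting material
2 | 3-chloro-3-methylbut-1-yne | C#CC(C)(C)Cl | starting material
3 | methyl 2-hydroxy-4-[(2-methylbut-3-yn-2-yl)oxy]benzoate | COC(=O)c1ccc(OC(C)(C)C#C)cc1O | intermediate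
4 | methyl 2-hydroxy-4-[(2-methylbut-3-en-2-yl)oxy]benzoate | COC(=O)c1ccc(OC(C)(C)C=C)cc1O | intermediate
5 | methyl 2,4-dihydroxy-3-prenylbenzoate | COC(=O)c1ccc(O)c(CC=C(C)C)c1O | intermediate
6 | 2,4-dihydroxy-3-prenylbenzoic acid | OC(=O)c1ccc(O)c(CC=C(C)C)c1O | intermediate
7 | 4-(TBSO)-2-hydroxy-3-prenylbenzoic acid | OC(=O)c1ccc(O[Si](C)(C)C(C)(C)C)c(CC=C(C)C)c1O | intermediate
8 | 4-hydroxy-3-iodobenzaldehyde | O=Cc1ccc(O)c(I)c1 | starting material
9 | 4-(TBSO)-3-iodobenzaldehyde | O=Cc1ccc(O[Si](C)(C)C(C)(C)C)c(I)c1 | intermediate
10 | tributyl(3-methylbut-2-en-1-yl)stannane | CCCC[Sn](CCCC)(CCCC)CC=C(C)C | starting material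
11 | 4-(TBSO)-3-prenylbenzaldehyde | O=Cc1ccc(O[Si](C)(C)C(C)(C)C)c(CC=C(C)C)c1 | intermediate
12 | rac-2-aryl-4H-1,3-benzodioxin-4-one | O=C1OC(c2ccc(O[Si](C)(C)C(C)(C)C)c(CC=C(C)C)c2)Oc2c(CC=C(C)C)c(O[Si](C)(C)C(C)(C)C)ccc12 | intermediate
13 | rac-2-aryl-4-methylidene-4H-1,3-benzodioxine | C=C1OC(c2ccc(O[Si](C)(C)C(C)(C)C)c(CC=C(C)C)c2)Oc2c(CC=C(C)C)c(O[Si](C)(C)C(C)(C)C)ccc12 | intermediate
14 | (2S)-7,4′-bis-O-TBS-glabrol | CC(C)=CCc1cc([C@@H]2CC(=O)c3ccc(O[Si](C)(C)C(C)(C)C)c(CC=C(C)C)c3O2)ccc1O[Si](C)(C)C(C)(C)C | intermediate
15 | (2S)-glabrol | CC(C)=CCc1cc([C@@H]2CC(=O)c3ccc(O)c(CC=C(C)C)c3O2)ccc1O | target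

## Summary
Total steps: 11. Longest linear sequence: 9 (steps 1–5, then 8–11).

**Three steps most likely to fail**

1. **Step 10 (new step).**
   - Risk: low ee from a loose ion pair or a poor fit of the large substrate in the anion pocket, racemic background from adventitious acid, or slow turnover because the product ketone holds the silylium.
   - Fallback (known chemistry): Rh(I)/chiral diene (or Pd(II)/t-BuPyOx) asymmetric 1,4-addition of an arylboronic acid to a chromone. The boronic acid is [4-(TBSO)-3-prenylphenyl]boronic acid, made from 4-bromo-2-prenylphenol with TBSCl, then n-BuLi/B(OiPr)3. The chromone is 7-(TBSO)-8-prenylchromone, made from 2,4-dihydroxyacetophenone by the same Claisen sequence, TBSCl and DMF-DMA cyclisation. This gives 14 directly, and step 11 follows.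

2. **Step 8 (union).**
   - Risk: the hindered aryl OTMS is a poor nucleophile, and the O-aryl/O-acyl acetal of an electron-rich aldehyde is labile.
   - Fallback: close the same ring oxidatively. Reduce 11 to the benzyl alcohol, Mitsunobu-etherify the 2-OH of the 4-O-TBS derivative of 5, and cleave the methyl ester with Me3SnOH. Then oxidise the electron-rich benzyl ether with anhydrous DDQ so that the neighbouring CO2H captures the oxocarbenium. This is the reaction type that converts PMB ethers into PMP acetals.

3. **Step 9 (methylenation).**
   - Risk: sluggish reaction of the electron-rich conjugated lactone, or premature thermal or Ti-promoted rearrangement of 13 to racemic 14.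
   - Fallback: accept rac-14 and take the stereochemistry from a known kinetic resolution. Ru(II)–TsDPEN asymmetric transfer hydrogenation (HCO2H/Et3N) of flavanones reduces the (R)-ketone and leaves (S)-14. The flavanol can be reoxidised, racemised with base and recycled.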